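The target is a cyclobutane whose C1 and C2 carry the danshensu ester carbonyls and whose C3 and C4 carry catechol rings; the C1 and C4 substituents lie on one face, those on C2 and C3 on the other. This is the substitution pattern of the achiral cis,trans,cis dianhydride of cyclobutane-1,2,3,4-tetracarboxylic acid, so both acyl–oxygen bonds are disconnected to that dianhydride and perbenzylated (R)-danshensu. One catalysed double alcoholysis at the two carbonyls related by the twofold axis attaches both side chains and makes all four ring carbons stereogenic in the right absolute sense. The acids left on C3 and C4 are then exchanged for aryl groups by decarboxylative coupling, and hydrogenolysis frees the target.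

Key step: step 2

Ring numbering used below: C1 and C2 bear the ester carbonyls, C3 and C4 the aryl groups or their carboxyl precursors; α is the face of the C1 and C4 substituents, β the face of the C2 and C3 substituents.

Assumption: the dihydroquinidine-derived ether catalyst is taken to be the pseudoenantiomer that sends the alcohol to the C1 and C2 carbonyls; if the first run shows the opposite sense, its dihydroquinine counterpart (DHQ)2AQN replaces it with nothing else changed.

Assumption: 4-bromo-1,2-bis(benzyloxy)benzene is taken as a purchasable aryl bromide; otherwise one benzylation of 4-bromocatechol supplies it.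

Remark on protection: benzyl groups are used on the side-chain carboxyl and on all catechol oxygens. They go on in one step, leave the carbinol less crowded than a tert-butyl ester would, and come off together under neutral conditions that cannot epimerise the cis aryl–ester pairs.

Step 1
Reactants: 1 danshensu, (2R)-3-(3,4-dihydroxyphenyl)-2-hydroxypropanoic acid
Product: 2 benzyl (2R)-3-[3,4-bis(benzyloxy)phenyl]-2-hydroxypropanoate
Conditions: BnBr (3.3 equiv), K2CO3 (3.5 equiv), DMF, N2, 0 °C to rt
Reagents that add atoms: benzyl bromide, BrCc1ccccc1
Why: Williamson-type O-alkylation in which carbonate deprotonates only the carboxylic acid and the two phenols, so the three benzyl groups go to these oxygens, the less acidic secondary hydroxyl stays free and the (R)-centre is not touched.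

Step 2
Reactants: 3 cis,trans,cis-cyclobutane-1,2,3,4-tetracarboxylic dianhydride (anhydride rings across C1/C4 on the α face and across C2/C3 on the β face); 2 benzyl (2R)-3-[3,4-bis(benzyloxy)phenyl]-2-hydroxypropanoate (2.2 equiv)
Product: 5 C1α,C2β-bis{[(2R)-1-(benzyloxy)-3-[3,4-bis(benzyloxy)phenyl]-1-oxopropan-2-yl]oxycarbonyl}cyclobutane-C3β,C4α-dicarboxylic acid, via mono-ester acid anhydride 4 (not isolated)
Conditions: (DHQD)2AQN [hydroquinidine anthraquinone-1,4-diyl diether] (30 mol%), 4 Å MS, THF/MTBE, −20 °C to rt; 1 M HCl wash
Reagents that add atoms: none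
Why: Proposed new method: the quinuclidine nitrogen of the alkaloid ether acts as a general base on the hydroxyl of 2 (an α-hydroxy ester and therefore more acidic than a simple secondary alcohol) while its chiral pocket exposes one of the two enantiotopic carbonyls of a strained, cyclobutane-fused anhydride ring, and acyl transfer then gives the ammonium carboxylate; the same event on the second ring of 4 gives 5, and no ring is closed. The closest known reaction type is the cinchona-alkaloid-catalysed alcoholysis of cyclic meso anhydrides, cis-cyclobutane-1,2-dicarboxylic anhydride among them, with primary alcohols; what is new is a hindered secondary alcohol as the nucleophile and two anhydride rings in one substrate. No stereocentre is made from a trigonal atom: C1 to C4 keep the relative configuration of 3 and become stereogenic through the choice of carbonyl, which is controlled by the catalyst together with the (R)-centre of 2. The step needs the same choice in both rings, and because the C1 and C2 carbonyls are interchanged by the twofold axis of 3 (those on C3 and C4 being their mirror images), an unchanged catalyst preference in the second opening leads to the C1,C2-diester and not to the C1,C3-isomer. A wrong first opening is carried mainly into the unsymmetrical C1,C3-type diester, a separable constitutional isomer, so the second opening also raises the purity of the twofold-symmetric product. The catalyst has no free hydroxyl group that could compete with the slow alcohol for the anhydride, and it is washed away from the diacid with dilute acid.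

Step 3
Reactants: 5 C1α,C2β-bis(protected danshensu ester) C3β,C4α-diacid
Product: 6 bis(4,5,6,7-tetrachloro-1,3-dioxoisoindolin-2-yl) ester of 5 at the C3β and C4α carboxyl groups
Conditions: N-hydroxytetrachlorophthalimide (2.2 equiv), DIC (2.4 equiv), DMAP (5 mol%), CH2Cl2, 0 °C to rt; filtration, short silica plug
Reagents that add atoms: N-hydroxytetrachlorophthalimide, O=C1N(O)C(=O)c2c(Cl)c(Cl)c(Cl)c(Cl)c12
Why: Carbodiimide (Steglich-type) esterification of both acids with the N-hydroxyimide gives the redox-active esters; the two acids are trans and cannot close to a cyclic anhydride, and low temperature with little DMAP guards the activated centres against epimerisation.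

Step 4
Reactants: 6 bis(tetrachlorophthalimidoyl) ester; 7 4-bromo-1,2-bis(benzyloxy)benzene
Product: 11 C1α,C2β-bis{[(2R)-1-(benzyloxy)-3-[3,4-bis(benzyloxy)phenyl]-1-oxopropan-2-yl]oxycarbonyl}-C3β,C4α-bis[3,4-bis(benzyloxy)phenyl]cyclobutane, via aryllithium 8 (not isolated), via arylzinc chloride 9 (not isolated), via mono-aryl redox-active ester 10 (not isolated)
Conditions: 7 (6 equiv), n-BuLi, THF, −78 °C; ZnCl2, −78 °C to rt (separate flask); then 6, NiCl2(dme) (40 mol%), 4,4'-di-tert-butyl-2,2'-bipyridine (80 mol%), THF/DMF, rt
Reagents that add atoms: none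
Why: Bromine–lithium exchange and transmetalation give the arylzinc, and the nickel-catalysed decarboxylative Negishi-type arylation of redox-active esters then turns each N-acyloxyimide into carbon dioxide and a cyclobutyl radical that is captured by the aryl nickel species and reductively eliminated; at C3 and then at C4 the face that must receive the aryl group carries only one cis neighbour (the adjacent ester) whereas the other face carries the adjacent acyl or aryl group and the cross-ring ester, so each aryl group should enter on the face the carboxyl left and give the C3β,C4α diaryl compound.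

Step 5
Reactants: 11 decabenzyl-protected diaryl diester
Product: 12 CNP0163929.1, bis[(1R)-1-carboxy-2-(3,4-dihydroxyphenyl)ethyl] (1R,2R,3R,4R)-3,4-bis(3,4-dihydroxyphenyl)cyclobutane-1,2-dicarboxylate
Conditions: H2 (1 atm), 10% Pd/C, degassed THF/EtOAc, rt; filtration under argon, reverse-phase purification
Reagents that add atoms: none
Why: Heterogeneous hydrogenolysis cleaves the eight benzyl ethers and the two benzyl esters under neutral conditions that leave the secondary alkyl esters, the cyclobutane and the base-sensitive cis aryl–ester relationships untouched.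

Compound list
1 | danshensu, (2R)-3-(3,4-dihydroxyphenyl)-2-hydroxypropanoic acid | O[C@H](Cc1ccc(O)c(O)c1)C(=O)O | starting material
2 | benzyl (2R)-3-[3,4-bis(benzyloxy)phenyl]-2-hydroxypropanoate | O[C@H](Cc1ccc(OCc2ccccc2)c(OCc2ccccc2)c1)C(=O)OCc1ccccc1 | intermediate
3 | cis,trans,cis-cyclobutane-1,2,3,4-tetracarboxylic dianhydride (achiral; each anhydride ring cis-fused, the two rings on opposite faces) | O=C1OC(=O)[C@H]2[C@@H]1[C@@H]3C(=O)OC(=O)[C@H]23 | starting material
4 | mono-opened intermediate: protected danshensu ester on C1α, free acid on C4α, C2/C3 anhydride ring intact on the β face | O=C(O[C@H](Cc1ccc(OCc2ccccc2)c(OCc2ccccc2)c1)C(=O)OCc1ccccc1)[C@H]1[C@@H]2C(=O)OC(=O)[C@@H]2[C@H]1C(=O)O | intermediate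
5 | twofold-symmetric diester diacid: protected danshensu esters on C1α and C2β, free acids on C3β and C4α | O=C(O[C@H](Cc1ccc(OCc2ccccc2)c(OCc2ccccc2)c1)C(=O)OCc1ccccc1)[C@H]1[C@H](C(=O)O[C@H](Cc2ccc(OCc3ccccc3)c(OCc3ccccc3)c2)C(=O)OCc2ccccc2)[C@H](C(=O)O)[C@H]1C(=O)O | intermediate
6 | bis(4,5,6,7-tetrachloro-1,3-dioxoisoindolin-2-yl) ester of 5 at the C3β and C4α carboxyl groups | O=C(O[C@H](Cc1ccc(OCc2ccccc2)c(OCc2ccccc2)c1)C(=O)OCc1ccccc1)[C@H]1[C@H](C(=O)O[C@H](Cc2ccc(OCc3ccccc3)c(OCc3ccccc3)c2)C(=O)OCc2ccccc2)[C@H](C(=O)ON2C(=O)c3c(Cl)c(Cl)c(Cl)c(Cl)c3C2=O)[C@H]1C(=O)ON1C(=O)c2c(Cl)c(Cl)c(Cl)c(Cl)c2C1=O | intermediate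
7 | 4-bromo-1,2-bis(benzyloxy)benzene | Brc1ccc(OCc2ccccc2)c(OCc2ccccc2)c1 | starting material
8 | [3,4-bis(benzyloxy)phenyl]lithium | [Li]c1ccc(OCc2ccccc2)c(OCc2ccccc2)c1 | intermediate
9 | [3,4-bis(benzyloxy)phenyl]zinc chloride | Cl[Zn]c1ccc(OCc2ccccc2)c(OCc2ccccc2)c1 | intermediate
10 | mono-coupled intermediate: 3,4-bis(benzyloxy)phenyl on C3β, tetrachlorophthalimidoyl ester on C4α, protected danshensu esters on C1α and C2β | O=C(O[C@H](Cc1ccc(OCc2ccccc2)c(OCc2ccccc2)c1)C(=O)OCc1ccccc1)[C@H]1[C@H](C(=O)O[C@H](Cc2ccc(OCc3ccccc3)c(OCc3ccccc3)c2)C(=O)OCc2ccccc2)[C@H](c2ccc(OCc3ccccc3)c(OCc3ccccc3)c2)[C@H]1C(=O)ON1C(=O)c2c(Cl)c(Cl)c(Cl)c(Cl)c2C1=O | intermediate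
11 | decabenzyl-protected target: protected danshensu esters on C1α and C2β, 3,4-bis(benzyloxy)phenyl groups on C3β and C4α | O=C(O[C@H](Cc1ccc(OCc2ccccc2)c(OCc2ccccc2)c1)C(=O)OCc1ccccc1)[C@H]1[C@H](C(=O)O[C@H](Cc2ccc(OCc3ccccc3)c(OCc3ccccc3)c2)C(=O)OCc2ccccc2)[C@H](c2ccc(OCc3ccccc3)c(OCc3ccccc3)c2)[C@H]1c1ccc(OCc2ccccc2)c(OCc2ccccc2)c1 | intermediate
12 | CNP0163929.1, bis[(1R)-1-carboxy-2-(3,4-dihydroxyphenyl)ethyl] (1R,2R,3R,4R)-3,4-bis(3,4-dihydroxyphenyl)cyclobutane-1,2-dicarboxylate | O=C(O[C@H](Cc1ccc(O)c(O)c1)C(=O)O)[C@H]1[C@H](C(=O)O[C@H](Cc2ccc(O)c(O)c2)C(=O)O)[C@H](c2ccc(O)c(O)c2)[C@H]1c1ccc(O)c(O)c1 | target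

Total step count: 5. Longest linear sequence: 5 steps (1 to 12 through 2, 5, 6 and 11).

Steps most likely to fail

Step 2. Acyl transfer to the hindered secondary alcohol may be so slow that uncatalysed or mismatched opening takes over, so that the choice between enantiotopic carbonyls is lost and the three isomeric diesters form together. The fallback uses known chemistry, sets out from 3 and comes back at 5. It separates the desymmetrisation from the attachment of the side chain:
- The dianhydride is opened twice with allyl alcohol, a primary alcohol within the established scope of alkaloid-mediated alcoholysis, under the pseudoenantiomeric (DHQ)2AQN so that the allyl esters go to the C3 and C4 carbonyls. This gives the C3β,C4α-diallyl ester C1α,C2β-diacid F1.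
- Steglich esterification of its two acids with 2 (EDC·HCl, catalytic DMAP, CH2Cl2, 0 °C) gives the C1α,C2β-bis(protected danshensu) C3β,C4α-diallyl tetraester F2.
- Deallylation with Pd(PPh3)4 and morpholine in THF releases 5.

Step 4. Capture of the first cyclobutyl radical may show poor facial selectivity, the aryl group entering cis to the remaining acyl group, which the second coupling would carry through to the all-trans diaryl isomer; premature reduction of the radical is a lesser loss. The fallback sets out from 2 and 7 and comes back at 11. It builds the ring by a photocycloaddition that joins each aryl carbon to an ester carbon with the cis relation: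
- Compound 2 is acylated with fumaryl chloride (pyridine, CH2Cl2, 0 °C) to the bis(protected danshensu) fumarate F3.
- Compound 7 is coupled twice with (E)-1,2-bis(pinacolatoboryl)ethene (Suzuki–Miyaura, Pd(PPh3)4, K2CO3, dioxane/water, 90 °C) to (E)-3,3',4,4'-tetrakis(benzyloxy)stilbene F4.
- Irradiation of F4 with F3 through Pyrex in benzene should give the [2+2] adduct by way of the singlet exciplex. This mode is known for trans-stilbene and fumarate esters to keep both trans relations and to place each aryl group cis to its neighbouring ester.
- The product would be 11 together with the diastereomer of mirror-image ring configuration, to be separated by chromatography.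

Step 5. Removal of ten benzyl groups may stall at partly benzylated material, or the free catechols may oxidise on the catalyst. The fallback sets out from 11 and comes back at 12. It replaces hydrogenolysis by Lewis-acid dealkylation with BCl3 and pentamethylbenzene as cation scavenger in CH2Cl2 at −78 °C, followed by a methanol quench. This cleaves benzyl ethers and benzyl esters and leaves the secondary alkyl esters intact.

Further compounds
F1 | step 2 | C3β,C4α-diallyl ester C1α,C2β-diacid of cyclobutane-1,2,3,4-tetracarboxylic acid | OC(=O)[C@H]1[C@H](C(=O)O)[C@H](C(=O)OCC=C)[C@H]1C(=O)OCC=C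
F2 | step 2 | C1α,C2β-bis(protected danshensu) C3β,C4α-diallyl tetraester | O=C(O[C@H](Cc1ccc(OCc2ccccc2)c(OCc2ccccc2)c1)C(=O)OCc1ccccc1)[C@H]1[C@H](C(=O)O[C@H](Cc2ccc(OCc3ccccc3)c(OCc3ccccc3)c2)C(=O)OCc2ccccc2)[C@H](C(=O)OCC=C)[C@H]1C(=O)OCC=C
F3 | step 4 | bis{(2R)-1-(benzyloxy)-3-[3,4-bis(benzyloxy)phenyl]-1-oxopropan-2-yl} fumarate | O=C(/C=C/C(=O)O[C@H](Cc1ccc(OCc2ccccc2)c(OCc2ccccc2)c1)C(=O)OCc1ccccc1)O[C@H](Cc1ccc(OCc2ccccc2)c(OCc2ccccc2)c1)C(=O)OCc1ccccc1
F4 | step 4 | (E)-3,3',4,4'-tetrakis(benzyloxy)stilbene | O(Cc1ccccc1)c1ccc(/C=C/c2ccc(OCc3ccccc3)c(OCc3ccccc3)c2)cc1OCc1ccccc1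
F0 | step 5 | none | none
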